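**Retrosynthetic overview**
- The target is reached from a 5-dimethoxymethyl-7-methoxy-2,3-dihydrobenzofuran; the C7'–C9' chain is grown last from the masked C7' aldehyde (hydrolysis, Horner–Wadsworth–Emmons, reduction, desilylation).
- Feature used: the ring-fusion carbons C4' (oxygen-bearing) and C3' are the carbonyl and alpha carbons of a trans 4-(silyloxymethyl)-5-aryl gamma-butyrolactone that already holds O, C7 and C8, so the benzene ring C1'–C6' is built last, on the lactone.
- Key disconnection C6'–C1': thermal 6π-electrocyclisation of the triene C6'=C5'–C4'=C3'–C2'=C1' (central bond = dihydrofuran enol ether), then dehydrogenation.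
- Triene from C4'–C5' Stille coupling of a dienyl ketene acetal phosphate with a 1-methoxyvinylstannane; phosphate from gamma-deprotonation/O-phosphorylation of the alpha-(3,3-dimethoxypropylidene) lactone (C3'–C2' by aldol/dehydration).
- Lactone from an Evans syn-aldol (C7–C8, both stereocentres), reduction, silylation, alkene cleavage and oxidation; ring order: oxolane ring (O–C7–C8–C3'–C4') first, benzene ring second.

Key step: step 13

Remark: neolignan locants are used (C7, C8, C9 on the trimethoxyphenylpropane unit, primed locants on the other unit), Ar = 3,4,5-trimethoxyphenyl, TBS = tert-butyldimethylsilyl; the syn-aldol is required because the aldol oxygen and the allyl carbon both become ring atoms, so syn in the open chain corresponds to trans in the lactone.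

**Step 1**
Reactants: 1 pent-4-enoic acid; 2 (R)-4-benzyloxazolidin-2-one
Product: 4 (R)-4-benzyl-3-(pent-4-enoyl)oxazolidin-2-one, via mixed pivalic anhydride 3 (not isolated)
Conditions: PivCl, Et3N, THF, −20 °C; then LiCl, 2, −20 °C to rt
Reagents that add atoms: none
Why: N-acylation of the oxazolidinone through the mixed pivalic anhydride with LiCl activation is a standard mild imide synthesis that leaves the terminal alkene untouched.

**Step 2**
Reactants: 4 (R)-4-benzyl-3-(pent-4-enoyl)oxazolidin-2-one; 5 3,4,5-trimethoxybenzaldehyde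
Product: 7 (R)-4-benzyl-3-[(2R,3R)-3-hydroxy-2-(prop-2-en-1-yl)-3-Ar-propanoyl]oxazolidin-2-one, via (Z)-dibutylboron enolate 6 (not isolated)
Conditions: Bu2BOTf, i-Pr2NEt, CH2Cl2, 0 °C; then 5, −78 to 0 °C; pH 7 buffer, MeOH, 30% H2O2, 0 °C
Reagents that add atoms: none
Why: Evans syn-aldol, in which the (Z)-boron enolate reacts through a closed Zimmerman–Traxler chair on the face away from the benzyl group of the (R)-auxiliary and should set C8 (2R) and C7 (3R) in the syn relationship; the aromatic aldehyde cannot enolise.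

**Step 3**
Reactants: 7 syn-aldol imide
Product: 9 (1R,2S)-2-(prop-2-en-1-yl)-1-Ar-propane-1,3-diol, via beta-hydroxy aldehyde 8 (not isolated)
Conditions: LiBH4, H2O (1 equiv), THF, 0 °C
Reagents that add atoms: none
Why: Reductive removal of the auxiliary with LiBH4 attacks the exocyclic imide carbonyl, passes through aldehyde 8 and should give the diol without touching the alkene or epimerising C8.

**Step 4**
Reactants: 9 diol
Product: 10 (1R,2S)-2-(TBSO-methyl)-1-Ar-pent-4-en-1-ol
Conditions: TBSCl (1.05 equiv), imidazole, CH2Cl2, 0 °C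
Reagents that add atoms: tert-butyldimethylsilyl chloride, CC(C)(C)[Si](C)(C)Cl
Why: Silyl ether formation is much faster at the primary hydroxyl than at the hindered secondary benzylic one, which leaves O7 free to become the ring oxygen.

**Step 5**
Reactants: 10 mono-silyl ether
Product: 13 (4S,5R)-4-(TBSO-methyl)-5-Ar-oxolan-2-ol (both anomers), via triol 11 (not isolated), via hydroxy aldehyde 12 (not isolated)
Conditions: OsO4 (cat.), NaIO4, 2,6-lutidine, dioxane/H2O (3:1), rt
Reagents that add atoms: osmium tetroxide, O=[Os](=O)(=O)=O (donor of the new oxygen, restored by sodium periodate, [Na+].[O-]I(=O)(=O)=O)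
Why: Lemieux–Johnson cleavage (dihydroxylation, then periodate glycol cleavage) removes the terminal carbon, and the aldehyde is trapped at once by the C7 hydroxyl as the five-membered lactol; this buffered oxidant spares the electron-rich arene that ozone could attack.

**Step 6**
Reactants: 13 lactol
Product: 14 (4S,5R)-4-(TBSO-methyl)-5-Ar-oxolan-2-one
Conditions: TEMPO (cat.), PhI(OAc)2, CH2Cl2, rt
Reagents that add atoms: none
Why: Oxoammonium (TEMPO) oxidation of a lactol to the lactone is mild and near neutral, so the silyl ether, the benzylic C7–O bond and the trans relationship of C7 and C8 should be kept.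

**Step 7**
Reactants: 15 1,1,3,3-tetramethoxypropane
Product: 16 3,3-dimethoxypropanal
Conditions: H2O (1.0 equiv), Amberlyst-15 (cat.), rt; filter; distil at reduced pressure and use at once
Reagents that add atoms: water, O
Why: Acid-catalysed hydrolysis of one acetal group with a single equivalent of water should give the mono-aldehyde, which is used fresh because it loses methanol on standing.

**Step 8**
Reactants: 14 lactone; 16 3,3-dimethoxypropanal
Product: 18 (4S,5R)-3-(1-hydroxy-3,3-dimethoxypropyl)-4-(TBSO-methyl)-5-Ar-oxolan-2-one (3,4-trans; carbinol epimers), via lithium enolate 17 (not isolated)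
Conditions: LiN(SiMe3)2, THF, −78 °C; then 16, −78 °C; AcOH quench
Reagents that add atoms: none
Why: Lithium enolate aldol addition at −78 °C should outrun deprotonation of the aldehyde, and the enolate cannot eliminate because both oxygen substituents are gamma to C3'; the new stereocentres are removed in step 9.

**Step 9**
Reactants: 18 beta-hydroxy lactone
Product: 20 (3E,4S,5R)-3-(3,3-dimethoxypropylidene)-4-(TBSO-methyl)-5-Ar-oxolan-2-one, via mesylate 19 (not isolated)
Conditions: MsCl, Et3N, CH2Cl2, 0 °C; then DBU, 0 °C to rt (short contact)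
Reagents that add atoms: none
Why: Mesylation and E1cB elimination complete the aldol condensation and should give mainly the (E)-alkylidene lactone; either alkene isomer serves because the C3'=C2' geometry is lost in step 10.

**Step 10**
Reactants: 20 alkylidene lactone
Product: 22 diphenyl (4S,5R)-4-(TBSO-methyl)-3-[(E)-3,3-dimethoxyprop-1-en-1-yl]-5-Ar-4,5-dihydrofuran-2-yl phosphate, via potassium dienolate 21 (not isolated)
Conditions: (PhO)2P(O)Cl, HMPA, THF, −78 °C; KN(SiMe3)2 added last, −78 °C; Et3N-buffered work-up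
Reagents that add atoms: diphenyl chlorophosphate, O=P(Cl)(Oc1ccccc1)Oc1ccccc1
Why: Vinylogous (gamma) deprotonation at C1' gives the extended dienolate, which the hard phosphoryl chloride traps on oxygen as in the known conversion of lactone enolates into ketene acetal phosphates; allylic 1,3-strain against C8 should turn the acetal carbon outward to give the (E)-C2'=C1' bond, and trapping in the flask keeps the dienolate too short-lived to lose methoxide.

**Step 11**
Reactants: 23 methyl vinyl ether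
Product: 25 tributyl(1-methoxyethenyl)stannane, via 1-methoxyvinyllithium 24 (not isolated)
Conditions: t-BuLi, THF, −78 to 0 °C; then Bu3SnCl, −78 °C to rt; distil
Reagents that add atoms: tributyltin chloride, CCCC[Sn](Cl)(CCCC)CCCC
Why: alpha-Lithiation of the vinyl ether followed by stannylation is the standard route to 1-alkoxyvinylstannanes.

**Step 12**
Reactants: 22 ketene acetal phosphate; 25 tributyl(1-methoxyethenyl)stannane
Product: 26 (2R,3S)-3-(TBSO-methyl)-4-[(E)-3,3-dimethoxyprop-1-en-1-yl]-5-(1-methoxyethenyl)-2-Ar-2,3-dihydrofuran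
Conditions: Pd(PPh3)4 (5 mol%), LiCl, THF, 60 °C; chromatography on Et3N-deactivated silica
Reagents that add atoms: none
Why: Stille cross-coupling, in which zerovalent palladium inserts into the C4'–O bond of the ketene acetal phosphate and the alkoxyvinyl group is transferred from tin with LiCl assistance, as known for lactone-derived ketene acetal phosphates; neither the alkene geometry nor the stereocentres take part.

**Step 13**
Reactants: 26 triene
Product: 28 (2R,3S)-3-(TBSO-methyl)-5-(dimethoxymethyl)-7-methoxy-2-Ar-2,3-dihydro-1-benzofuran, via cyclohexadiene 27 (not isolated)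
Conditions: K2CO3 (solid), degassed PhMe, 130 °C (sealed, base-washed tube); then DDQ (1.05 equiv), 0 °C to rt
Reagents that add atoms: none
Why: Proposed new method: heating populates the s-cis,s-cis conformer of the triene C6'=C5'–C4'=C3'–C2'=C1', whose central C4'=C3' bond is held cis by the dihydrofuran, and a thermally allowed six-electron disrotatory electrocyclisation joins C6' to C1' and closes the six-membered carbocycle C1'–C6'. The closest known reaction type is the thermal 6π-electrocyclisation of 1,3,5-hexatrienes followed by quinone dehydrogenation to arenes; new here is a triene whose central bond is a cyclic enol ether flanked by a 1-methoxyvinyl terminus and an allylic acetal. DDQ then abstracts hydride from C1' or C6' of cyclohexadiene 27 to give a cation stabilised by the two oxygen substituents, and proton loss gives the benzene ring. The only new stereocentre, C1' of 27, is transient and is erased on aromatisation, while C7 and C8 lie outside the reacting array and keep the trans relationship set in the lactone. Regiochemistry is fixed by connectivity, and the (E)-geometry at C2'=C1' keeps the acetal carbon outside the closing termini so that no inward substituent retards the disrotation. The selectivity needed is loss of hydrogen over loss of methanol or a [1,5]-hydrogen shift from C8, which base-buffered neutral heating and oxidation at low temperature only after closure should secure.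

**Step 14**
Reactants: 28 benzofuran acetal
Product: 29 (2R,3S)-3-(TBSO-methyl)-7-methoxy-2-Ar-2,3-dihydro-1-benzofuran-5-carbaldehyde
Conditions: PPTS (cat.), acetone/H2O (10:1), rt
Reagents that add atoms: water, O
Why: Mild acid-catalysed acetal hydrolysis should free the aromatic aldehyde quickly, an aryl dimethyl acetal being far more labile than the primary silyl ether.

**Step 15**
Reactants: 29 aldehyde
Product: 30 ethyl (2E)-3-[(2R,3S)-3-(TBSO-methyl)-7-methoxy-2-Ar-2,3-dihydro-1-benzofuran-5-yl]prop-2-enoate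
Conditions: (EtO)2P(O)CH2CO2Et, NaH, THF, 0 °C to rt
Reagents that add atoms: triethyl phosphonoacetate, CCOC(=O)CP(=O)(OCC)OCC
Why: Horner–Wadsworth–Emmons olefination with the stabilised phosphonate anion should give the (E)-cinnamate under thermodynamic control.

**Step 16**
Reactants: 30 cinnamate ester
Product: 32 (2E)-3-[(2R,3S)-3-(TBSO-methyl)-7-methoxy-2-Ar-2,3-dihydro-1-benzofuran-5-yl]prop-2-en-1-ol, via enal 31 (not isolated)
Conditions: i-Bu2AlH (2.5 equiv), CH2Cl2, −78 °C; aqueous potassium sodium tartrate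
Reagents that add atoms: none
Why: 1,2-Reduction of the conjugated ester with excess i-Bu2AlH at low temperature should give the (E)-allylic alcohol through enal 31 without conjugate reduction.

**Step 17**
Reactants: 32 silyl ether
Product: 33 (-)-(7R,8S,7'E)-3,4,5,5'-tetramethoxy-4',7-epoxy-8,3'-neolign-7'-ene-9,9'-diol
Conditions: Bu4NF, THF, 0 °C to rt
Reagents that add atoms: none
Why: Fluoride-mediated silyl ether cleavage frees the C9 hydroxyl without touching the allylic alcohol or the benzylic ether.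

**Compound list**
1 | pent-4-enoic acid | C=CCCC(=O)O | starting material
2 | (R)-4-benzyloxazolidin-2-one | O=C1N[C@H](Cc2ccccc2)CO1 | starting material
3 | pent-4-enoic pivalic anhydride | C=CCCC(=O)OC(=O)C(C)(C)C | intermediate
4 | (R)-4-benzyl-3-(pent-4-enoyl)oxazolidin-2-one | C=CCCC(=O)N1[C@H](Cc2ccccc2)COC1=O | intermediate
5 | 3,4,5-trimethoxybenzaldehyde | COc1cc(C=O)cc(OC)c1OC | starting material
6 | (Z)-dibutylboron enolate of 4 | C=CC/C=C(\OB(CCCC)CCCC)N1[C@H](Cc2ccccc2)COC1=O | intermediate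
7 | (R)-4-benzyl-3-[(2R,3R)-3-hydroxy-2-(prop-2-en-1-yl)-3-(3,4,5-trimethoxyphenyl)propanoyl]oxazolidin-2-one | COc1cc([C@H](O)[C@@H](CC=C)C(=O)N2[C@H](Cc3ccccc3)COC2=O)cc(OC)c1OC | intermediate
8 | (2R,3R)-3-hydroxy-2-(prop-2-en-1-yl)-3-(3,4,5-trimethoxyphenyl)propanal | COc1cc([C@H](O)[C@@H](CC=C)C=O)cc(OC)c1OC | intermediate
9 | (1R,2S)-2-(prop-2-en-1-yl)-1-(3,4,5-trimethoxyphenyl)propane-1,3-diol | COc1cc([C@H](O)[C@@H](CC=C)CO)cc(OC)c1OC | intermediate
10 | (1R,2S)-2-{[tert-butyl(dimethyl)silyl]oxymethyl}-1-(3,4,5-trimethoxyphenyl)pent-4-en-1-ol | COc1cc([C@H](O)[C@@H](CC=C)CO[Si](C)(C)C(C)(C)C)cc(OC)c1OC | intermediate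
11 | (4S,5R)-4-{[tert-butyl(dimethyl)silyl]oxymethyl}-5-(3,4,5-trimethoxyphenyl)pentane-1,2,5-triol (C2 epimers) | COc1cc([C@H](O)[C@@H](CC(O)CO)CO[Si](C)(C)C(C)(C)C)cc(OC)c1OC | intermediate
12 | (3S,4R)-3-{[tert-butyl(dimethyl)silyl]oxymethyl}-4-hydroxy-4-(3,4,5-trimethoxyphenyl)butanal | COc1cc([C@H](O)[C@@H](CC=O)CO[Si](C)(C)C(C)(C)C)cc(OC)c1OC | intermediate
13 | (4S,5R)-4-{[tert-butyl(dimethyl)silyl]oxymethyl}-5-(3,4,5-trimethoxyphenyl)oxolan-2-ol (anomers) | COc1cc([C@@H]2OC(O)C[C@H]2CO[Si](C)(C)C(C)(C)C)cc(OC)c1OC | intermediate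
14 | (4S,5R)-4-{[tert-butyl(dimethyl)silyl]oxymethyl}-5-(3,4,5-trimethoxyphenyl)oxolan-2-one | COc1cc([C@@H]2OC(=O)C[C@H]2CO[Si](C)(C)C(C)(C)C)cc(OC)c1OC | intermediate
15 | 1,1,3,3-tetramethoxypropane | COC(CC(OC)OC)OC | starting material
16 | 3,3-dimethoxypropanal | COC(CC=O)OC | intermediate
17 | lithium enolate of lactone 14 | COc1cc([C@@H]2OC([O-])=C[C@H]2CO[Si](C)(C)C(C)(C)C)cc(OC)c1OC.[Li+] | intermediate
18 | (4S,5R)-3-(1-hydroxy-3,3-dimethoxypropyl)-4-{[tert-butyl(dimethyl)silyl]oxymethyl}-5-(3,4,5-trimethoxyphenyl)oxolan-2-one | COc1cc([C@@H]2OC(=O)C(C(O)CC(OC)OC)[C@H]2CO[Si](C)(C)C(C)(C)C)cc(OC)c1OC | intermediate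
19 | methanesulfonate of 18 | COc1cc([C@@H]2OC(=O)C(C(OS(C)(=O)=O)CC(OC)OC)[C@H]2CO[Si](C)(C)C(C)(C)C)cc(OC)c1OC | intermediate
20 | (3E,4S,5R)-3-(3,3-dimethoxypropylidene)-4-{[tert-butyl(dimethyl)silyl]oxymethyl}-5-(3,4,5-trimethoxyphenyl)oxolan-2-one | COc1cc([C@@H]2OC(=O)/C(=C/CC(OC)OC)[C@H]2CO[Si](C)(C)C(C)(C)C)cc(OC)c1OC | intermediate
21 | potassium dienolate of 20 | COc1cc([C@@H]2OC([O-])=C(/C=C/C(OC)OC)[C@H]2CO[Si](C)(C)C(C)(C)C)cc(OC)c1OC.[K+] | intermediate
22 | diphenyl (4S,5R)-4-{[tert-butyl(dimethyl)silyl]oxymethyl}-3-[(E)-3,3-dimethoxyprop-1-en-1-yl]-5-(3,4,5-trimethoxyphenyl)-4,5-dihydrofuran-2-yl phosphate | COc1cc([C@@H]2OC(OP(=O)(Oc3ccccc3)Oc3ccccc3)=C(/C=C/C(OC)OC)[C@H]2CO[Si](C)(C)C(C)(C)C)cc(OC)c1OC | intermediate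
23 | methyl vinyl ether | COC=C | starting material
24 | 1-methoxyvinyllithium | [Li]C(=C)OC | intermediate
25 | tributyl(1-methoxyethenyl)stannane | CCCC[Sn](CCCC)(CCCC)C(=C)OC | intermediate
26 | (2R,3S)-3-{[tert-butyl(dimethyl)silyl]oxymethyl}-4-[(E)-3,3-dimethoxyprop-1-en-1-yl]-5-(1-methoxyethenyl)-2-(3,4,5-trimethoxyphenyl)-2,3-dihydrofuran | COc1cc([C@@H]2OC(C(=C)OC)=C(/C=C/C(OC)OC)[C@H]2CO[Si](C)(C)C(C)(C)C)cc(OC)c1OC | intermediate
27 | (2R,3S)-3-{[tert-butyl(dimethyl)silyl]oxymethyl}-5-(dimethoxymethyl)-7-methoxy-2-(3,4,5-trimethoxyphenyl)-2,3,5,6-tetrahydro-1-benzofuran (C5 epimers) | COc1cc([C@@H]2OC3=C(OC)CC(C(OC)OC)C=C3[C@H]2CO[Si](C)(C)C(C)(C)C)cc(OC)c1OC | intermediate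
28 | (2R,3S)-3-{[tert-butyl(dimethyl)silyl]oxymethyl}-5-(dimethoxymethyl)-7-methoxy-2-(3,4,5-trimethoxyphenyl)-2,3-dihydro-1-benzofuran | COc1cc([C@@H]2Oc3c(OC)cc(C(OC)OC)cc3[C@H]2CO[Si](C)(C)C(C)(C)C)cc(OC)c1OC | intermediate
29 | (2R,3S)-3-{[tert-butyl(dimethyl)silyl]oxymethyl}-7-methoxy-2-(3,4,5-trimethoxyphenyl)-2,3-dihydro-1-benzofuran-5-carbaldehyde | COc1cc([C@@H]2Oc3c(OC)cc(C=O)cc3[C@H]2CO[Si](C)(C)C(C)(C)C)cc(OC)c1OC | intermediate
30 | ethyl (2E)-3-[(2R,3S)-3-{[tert-butyl(dimethyl)silyl]oxymethyl}-7-methoxy-2-(3,4,5-trimethoxyphenyl)-2,3-dihydro-1-benzofuran-5-yl]prop-2-enoate | COc1cc([C@@H]2Oc3c(OC)cc(/C=C/C(=O)OCC)cc3[C@H]2CO[Si](C)(C)C(C)(C)C)cc(OC)c1OC | intermediate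
31 | (2E)-3-[(2R,3S)-3-{[tert-butyl(dimethyl)silyl]oxymethyl}-7-methoxy-2-(3,4,5-trimethoxyphenyl)-2,3-dihydro-1-benzofuran-5-yl]prop-2-enal | COc1cc([C@@H]2Oc3c(OC)cc(/C=C/C=O)cc3[C@H]2CO[Si](C)(C)C(C)(C)C)cc(OC)c1OC | intermediate
32 | (2E)-3-[(2R,3S)-3-{[tert-butyl(dimethyl)silyl]oxymethyl}-7-methoxy-2-(3,4,5-trimethoxyphenyl)-2,3-dihydro-1-benzofuran-5-yl]prop-2-en-1-ol | COc1cc([C@@H]2Oc3c(OC)cc(/C=C/CO)cc3[C@H]2CO[Si](C)(C)C(C)(C)C)cc(OC)c1OC | intermediate
33 | (-)-(7R,8S,7'E)-3,4,5,5'-tetramethoxy-4',7-epoxy-8,3'-neolign-7'-ene-9,9'-diol | COc1cc([C@@H]2Oc3c(OC)cc(/C=C/CO)cc3[C@H]2CO)cc(OC)c1OC | target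

**Step count**
Total: 17 steps. Longest linear sequence: 15 steps (steps 1–6, 8–10, 12–17); steps 7 and 11 prepare the two side reagents.

**Steps most likely to fail**

1. Step 13 (the step carrying the new method). The five-membered ring spreads the triene termini, so closure may need temperatures at which other processes compete: ionisation of the allylic acetal by traces of acid, a [1,5]-hydrogen shift from C8 that would erase that stereocentre, or loss of methanol instead of hydrogen from the dihydroarene. Fallback with known chemistry, setting out from lactone 14 and returning at aldehyde 29: 14 is converted with LiN(SiMe3)2 and Me3SiCl into the silyl ketene acetal (4S,5R)-4-(TBSO-methyl)-5-Ar-2-(trimethylsilyloxy)-4,5-dihydrofuran F1. Inverse-electron-demand Diels–Alder reaction of F1 with methyl 3-bromo-2-oxo-2H-pyran-5-carboxylate (toluene, 80–100 °C; the nucleophilic C3' bonds to C6 of the pyrone, C4' to the bromine-bearing C3) should give the bridged bicyclic lactone F2. F2 loses CO2 by retro-Diels–Alder reaction to the dihydroarene F3, which loses Me3SiOH to methyl (2R,3S)-7-bromo-3-(TBSO-methyl)-2-Ar-2,3-dihydro-1-benzofuran-5-carboxylate F4. Palladium-catalysed C–O coupling with methanol (Pd2(dba)3, t-BuBrettPhos, Cs2CO3, toluene) replaces the bromine at C5' by methoxy to give the 7-methoxy ester F5; i-Bu2AlH gives the benzylic alcohol F6, and MnO2 oxidises it to 29.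

2. Step 10. The dienolate may lose methoxide by vinylogous beta-elimination, may be phosphorylated on carbon, or may form with poor control of the C2'=C1' geometry. Fallback from alkylidene lactone 20, returning at triene 26 and bypassing steps 10 and 12: 1-methoxyvinyllithium 24 (from 23 and t-BuLi) is added to the lactone carbonyl of 20 at −78 °C to give the hemiketal (4S,5R)-3-(3,3-dimethoxypropylidene)-2-(1-methoxyethenyl)-4-(TBSO-methyl)-5-Ar-oxolan-2-ol F7, in equilibrium with its open hydroxy enone form. MsCl/Et3N ionises F7 to the ring oxocarbenium ion, which loses the C1' proton in a 1,4-elimination to give 26, so that no carbanion is ever formed next to the acetal.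

3. Step 12. Oxidative addition into the hindered tetrasubstituted ketene acetal phosphate may be slow, and protodestannylation of 25 or hydrolysis of the phosphate and of the acid-sensitive product may take over. Fallback from phosphate 22, returning at triene 26: palladium-catalysed methoxycarbonylation (Pd(OAc)2, PPh3, CO, MeOH, Et3N, DMF) gives methyl (4S,5R)-4-(TBSO-methyl)-3-[(E)-3,3-dimethoxyprop-1-en-1-yl]-5-Ar-4,5-dihydrofuran-2-carboxylate F8. Methylenation of the ester carbonyl of F8 with Cp2TiMe2 (toluene, 65 °C) turns the CO2Me group into the 1-methoxyvinyl group of 26.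

**Further compounds**
F1 | step 13 | (4S,5R)-4-{[tert-butyl(dimethyl)silyl]oxymethyl}-5-(3,4,5-trimethoxyphenyl)-2-(trimethylsilyloxy)-4,5-dihydrofuran | COc1cc([C@@H]2OC(O[Si](C)(C)C)=C[C@H]2CO[Si](C)(C)C(C)(C)C)cc(OC)c1OC
F2 | step 13 | bridged bicyclic lactone from F1 and methyl 3-bromo-2-oxo-2H-pyran-5-carboxylate (new centres undefined) | COc1cc([C@@H]2OC3(O[Si](C)(C)C)C(C4OC(=O)C3(Br)C=C4C(=O)OC)[C@H]2CO[Si](C)(C)C(C)(C)C)cc(OC)c1OC
F3 | step 13 | methyl (2R,3S)-7-bromo-3-{[tert-butyl(dimethyl)silyl]oxymethyl}-2-(3,4,5-trimethoxyphenyl)-7a-(trimethylsilyloxy)-2,3,3a,7a-tetrahydro-1-benzofuran-5-carboxylate | COc1cc([C@@H]2OC3(O[Si](C)(C)C)C(C=C(C(=O)OC)C=C3Br)[C@H]2CO[Si](C)(C)C(C)(C)C)cc(OC)c1OC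
F4 | step 13 | methyl (2R,3S)-7-bromo-3-{[tert-butyl(dimethyl)silyl]oxymethyl}-2-(3,4,5-trimethoxyphenyl)-2,3-dihydro-1-benzofuran-5-carboxylate | COc1cc([C@@H]2Oc3c(Br)cc(C(=O)OC)cc3[C@H]2CO[Si](C)(C)C(C)(C)C)cc(OC)c1OC
F5 | step 13 | methyl (2R,3S)-3-{[tert-butyl(dimethyl)silyl]oxymethyl}-7-methoxy-2-(3,4,5-trimethoxyphenyl)-2,3-dihydro-1-benzofuran-5-carboxylate | COc1cc([C@@H]2Oc3c(OC)cc(C(=O)OC)cc3[C@H]2CO[Si](C)(C)C(C)(C)C)cc(OC)c1OC
F6 | step 13 | [(2R,3S)-3-{[tert-butyl(dimethyl)silyl]oxymethyl}-7-methoxy-2-(3,4,5-trimethoxyphenyl)-2,3-dihydro-1-benzofuran-5-yl]methanol | COc1cc([C@@H]2Oc3c(OC)cc(CO)cc3[C@H]2CO[Si](C)(C)C(C)(C)C)cc(OC)c1OC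
F7 | step 10 | (3E,4S,5R)-3-(3,3-dimethoxypropylidene)-2-(1-methoxyethenyl)-4-{[tert-butyl(dimethyl)silyl]oxymethyl}-5-(3,4,5-trimethoxyphenyl)oxolan-2-ol | COc1cc([C@@H]2OC(O)(C(=C)OC)/C(=C/CC(OC)OC)[C@H]2CO[Si](C)(C)C(C)(C)C)cc(OC)c1OC
F8 | step 12 | methyl (4S,5R)-4-{[tert-butyl(dimethyl)silyl]oxymethyl}-3-[(E)-3,3-dimethoxyprop-1-en-1-yl]-5-(3,4,5-trimethoxyphenyl)-4,5-dihydrofuran-2-carboxylate | COc1cc([C@@H]2OC(C(=O)OC)=C(/C=C/C(OC)OC)[C@H]2CO[Si](C)(C)C(C)(C)C)cc(OC)c1OC
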